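**Plan**
- Retrosynthesis first cuts the aryl ester C–O bond between the ring A carbonyl and O3 of ring B. Ring A is then cut at C6–pentyl and C1–CO2H in a single operation, and ring B at C1–CO2H and C3–O.
- Enabling feature: in ring A the carbonyl-bearing C1 lies between the methoxy-bearing C2 and the pentyl-bearing C6. This is the pattern left when a carbon nucleophile and CO2 add across a C1–C6 aryne polarised by the C2 oxygen.
- Forward, ring A: 1-bromo-3,5-dimethoxybenzene is iodinated, then converted in one pot with pentylmagnesium bromide and CO2 into the ring A acid.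
- Forward, ring B: 5-propylresorcinol is carboxylated, esterified, formylated at C3, benzylated and oxidised to the ring B phenol.
- Both benzene rings are purchased intact and no ring is formed. The halves are joined by trifluoroacetic anhydride esterification and three benzyl groups are removed by hydrogenolysis.
- Stereochemistry: the target has no stereocentre and no stereogenic double bond, so none has to be set.

Key step: step 3

Remark: ring positions are counted from the carboxyl-bearing carbon (C1) of each ring; the C3 selectivity of the formylation in step 6 is an expectation from the substitution pattern, not an established result, and a fallback is given.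

Step 1
Reactants: 1 1-bromo-3,5-dimethoxybenzene
Product: 2 1-bromo-2-iodo-3,5-dimethoxybenzene
Conditions: N-iodosuccinimide (1.05 equiv), MeCN, rt, dark
Reagents that add atoms: N-iodosuccinimide, O=C1CCC(=O)N1I
Why: Electrophilic aromatic iodination should take place at C2, which is ortho to one methoxy group and para to the other, and not at C4 between the two methoxy groups, as is usual for halogenation of 5-substituted 1,3-dimethoxybenzenes.

Step 2
Reactants: 3 1-bromopentane
Product: 4 pentylmagnesium bromide
Conditions: Mg turnings (1.2 equiv), I2 (cat.), THF, 40 °C; titrate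
Reagents that add atoms: magnesium, [Mg]
Why: Grignard formation by insertion of magnesium into a primary carbon–bromine bond is routine and gives a THF solution of known titre for the next step.

Step 3
Reactants: 2 1-bromo-2-iodo-3,5-dimethoxybenzene; 4 pentylmagnesium bromide; 5 carbon dioxide
Product: 9 2,4-dimethoxy-6-pentylbenzoic acid, via 2-bromo-4,6-dimethoxyphenylmagnesium chloride 6 (not isolated), via 3,5-dimethoxybenzyne 7 (not isolated), via 2,4-dimethoxy-6-pentylphenylmagnesium bromide 8 (not isolated)
Conditions: iPrMgCl·LiCl (1.05 equiv), THF, −30 °C; then 4 (3 equiv), −30 → 60 °C; then CO2 gas, −20 °C → rt; aq. HCl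
Reagents that add atoms: none
Why: Iodine–magnesium exchange at the carbon–iodine bond gives arylmagnesium 6, which on warming expels MgBrCl toward bromide, the only leaving group available since methoxide does not leave, to form aryne 7; Grignard 4 then adds across the strained triple bond to give arylmagnesium 8, which CO2 carboxylates. The closest known reaction type is the one-pot aryne carbomagnesiation of 2-haloarylmagnesium halides followed by an electrophilic quench, including Grignard additions to 3-methoxyarynes. No ring is closed and no stereocentre is created. The step needs regioselective addition to the unsymmetrical aryne, and the methoxy group on the carbon next to the triple bond secures it: its inductive pull and the resulting angle distortion make the remote aryne carbon (future C6) the electrophilic one and place the carbanion on the carbon beside oxygen (future C1), where the methoxy group also chelates magnesium. Chemoselectivity rests on completing the exchange cold before 4 is added, so that little isopropyl nucleophile remains, and on a threefold excess of the unhindered primary Grignard 4, which should outrun addition of the hindered arylmagnesium 8 to the aryne.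

Step 4
Reactants: 10 5-propylresorcinol
Product: 11 2,4-dihydroxy-6-propylbenzoic acid
Conditions: MeOMgOCO2Me in DMF (4 equiv), 120 °C, N2; then cold aq. HCl
Reagents that add atoms: methoxymagnesium methyl carbonate, CO[Mg]OC(=O)OC
Why: Chelation-driven ortho-carboxylation of the phenol (a Kolbe–Schmitt-type carboxylation with a magnesium methyl carbonate) should occur at the ring carbon between a hydroxyl and the propyl group, ortho to one hydroxyl and para to the other, as is known for 5-alkylresorcinols.

Step 5
Reactants: 11 2,4-dihydroxy-6-propylbenzoic acid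
Product: 12 benzyl 2,4-dihydroxy-6-propylbenzoate
Conditions: BnBr (1.05 equiv), KHCO3 (1.1 equiv), DMF, rt
Reagents that add atoms: benzyl bromide, BrCc1ccccc1
Why: SN2 O-alkylation of the carboxylate, the only group that KHCO3 deprotonates to a useful extent, should give the benzyl ester and leave both phenols free.

Step 6
Reactants: 12 benzyl 2,4-dihydroxy-6-propylbenzoate
Product: 13 benzyl 3-formyl-2,4-dihydroxy-6-propylbenzoate
Conditions: MgCl2 (anhydrous, 3 equiv), Et3N (5 equiv), paraformaldehyde (6 equiv), MeCN, reflux; aq. HCl
Reagents that add atoms: paraformaldehyde (as formaldehyde), C=O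
Why: The magnesium-mediated ortho-formylation of phenols (Casnati–Skattebøl reaction) delivers formaldehyde from a magnesium phenoxide to an ortho carbon, and C3 is ortho to both phenoxides whereas C5 is ortho to only one and is flanked by the propyl group, so C3 should be formylated.

Step 7
Reactants: 13 benzyl 3-formyl-2,4-dihydroxy-6-propylbenzoate
Product: 14 benzyl 2,4-bis(benzyloxy)-3-formyl-6-propylbenzoate
Conditions: BnBr (2.5 equiv), K2CO3 (3 equiv), DMF, 60 °C
Reagents that add atoms: benzyl bromide, BrCc1ccccc1
Why: Williamson etherification under these conditions should alkylate both hydrogen-bonded phenols, the non-enolisable aldehyde and the benzyl ester being inert to carbonate base.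

Step 8
Reactants: 14 benzyl 2,4-bis(benzyloxy)-3-formyl-6-propylbenzoate
Product: 16 benzyl 2,4-bis(benzyloxy)-3-hydroxy-6-propylbenzoate, via benzyl 2,4-bis(benzyloxy)-3-(formyloxy)-6-propylbenzoate 15 (not isolated)
Conditions: mCPBA (1.3 equiv), CH2Cl2, 0 °C → rt; then K2CO3 (cat.), MeOH, 0 °C
Reagents that add atoms: 3-chloroperoxybenzoic acid (mCPBA), OOC(=O)c1cccc(Cl)c1
Why: Baeyer–Villiger oxidation of an electron-rich benzaldehyde flanked by two alkoxy groups proceeds with aryl migration (Dakin-type) to aryl formate 15, which brief base-catalysed methanolysis should cleave without touching the hindered benzyl ester.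

Step 9
Reactants: 9 2,4-dimethoxy-6-pentylbenzoic acid; 16 benzyl 2,4-bis(benzyloxy)-3-hydroxy-6-propylbenzoate
Product: 18 benzyl 2,4-bis(benzyloxy)-3-[(2,4-dimethoxy-6-pentylbenzoyl)oxy]-6-propylbenzoate, via 2,4-dimethoxy-6-pentylbenzoic trifluoroacetic anhydride 17 (not isolated)
Conditions: (CF3CO)2O (4 equiv), toluene, rt
Reagents that add atoms: none
Why: In this mixed-anhydride esterification, anhydride 17 ionises to an acylium ion stabilised by the ortho and para methoxy groups, a slim electrophile that should acylate the only free hydroxyl of 16 despite the flanking substituents on both partners, as in established depside couplings.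

Step 10
Reactants: 18 benzyl 2,4-bis(benzyloxy)-3-[(2,4-dimethoxy-6-pentylbenzoyl)oxy]-6-propylbenzoate
Product: 19 3-[(2,4-dimethoxy-6-pentylbenzoyl)oxy]-2,4-dihydroxy-6-propylbenzoic acid
Conditions: H2 (1 atm), 10% Pd/C, EtOAc, rt
Reagents that add atoms: none
Why: Catalytic hydrogenolysis should cleave the two benzyl ethers and the benzyl ester in one operation, while the aryl ester, the methyl ethers and both arenes are stable to H2 over Pd/C in an aprotic solvent.

**Compound list**
1 | 1-bromo-3,5-dimethoxybenzene | COc1cc(Br)cc(OC)c1 | starting material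
2 | 1-bromo-2-iodo-3,5-dimethoxybenzene | COc1cc(OC)c(I)c(Br)c1 | intermediate
3 | 1-bromopentane | CCCCCBr | starting material
4 | pentylmagnesium bromide | CCCCC[Mg]Br | intermediate
5 | carbon dioxide | O=C=O | starting material
6 | 2-bromo-4,6-dimethoxyphenylmagnesium chloride | COc1cc(OC)c([Mg]Cl)c(Br)c1 | intermediate
7 | 3,5-dimethoxybenzyne | COC1=CC#CC(OC)=C1 | intermediate
8 | 2,4-dimethoxy-6-pentylphenylmagnesium bromide | CCCCCc1cc(OC)cc(OC)c1[Mg]Br | intermediate
9 | 2,4-dimethoxy-6-pentylbenzoic acid | CCCCCc1cc(OC)cc(OC)c1C(=O)O | intermediate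
10 | 5-propylresorcinol | CCCc1cc(O)cc(O)c1 | starting material
11 | 2,4-dihydroxy-6-propylbenzoic acid | CCCc1cc(O)cc(O)c1C(=O)O | intermediate
12 | benzyl 2,4-dihydroxy-6-propylbenzoate | CCCc1cc(O)cc(O)c1C(=O)OCc1ccccc1 | intermediate
13 | benzyl 3-formyl-2,4-dihydroxy-6-propylbenzoate | CCCc1cc(O)c(C=O)c(O)c1C(=O)OCc1ccccc1 | intermediate
14 | benzyl 2,4-bis(benzyloxy)-3-formyl-6-propylbenzoate | CCCc1cc(OCc2ccccc2)c(C=O)c(OCc2ccccc2)c1C(=O)OCc1ccccc1 | intermediate
15 | benzyl 2,4-bis(benzyloxy)-3-(formyloxy)-6-propylbenzoate | CCCc1cc(OCc2ccccc2)c(OC=O)c(OCc2ccccc2)c1C(=O)OCc1ccccc1 | intermediate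
16 | benzyl 2,4-bis(benzyloxy)-3-hydroxy-6-propylbenzoate | CCCc1cc(OCc2ccccc2)c(O)c(OCc2ccccc2)c1C(=O)OCc1ccccc1 | intermediate
17 | 2,4-dimethoxy-6-pentylbenzoic trifluoroacetic anhydride | CCCCCc1cc(OC)cc(OC)c1C(=O)OC(=O)C(F)(F)F | intermediate
18 | benzyl 2,4-bis(benzyloxy)-3-[(2,4-dimethoxy-6-pentylbenzoyl)oxy]-6-propylbenzoate | CCCCCc1cc(OC)cc(OC)c1C(=O)Oc1c(OCc2ccccc2)cc(CCC)c(C(=O)OCc2ccccc2)c1OCc1ccccc1 | intermediate
19 | 3-[(2,4-dimethoxy-6-pentylbenzoyl)oxy]-2,4-dihydroxy-6-propylbenzoic acid | CCCCCc1cc(OC)cc(OC)c1C(=O)Oc1c(O)cc(CCC)c(C(=O)O)c1O | target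

**Count**
Total step count: 10. Longest linear sequence: 7 steps (steps 4 to 10, from 5-propylresorcinol). The ring A branch (steps 1 and 3, with the Grignard preparation of step 2) joins at step 9.

**Steps most likely to fail**

Step 3. The chelated 2-bromoarylmagnesium may lose MgBrCl only sluggishly. The aryne may also be captured by residual isopropyl species or by the product arylmagnesium instead of the pentyl Grignard, lowering conversion and purity. The fallback sets out from 1 and 4 and abandons the aryne for electrophilic substitution. A Kumada–Corriu coupling with NiCl2(dppp) as catalyst in THF should give 1,3-dimethoxy-5-pentylbenzene F1. Vilsmeier–Haack formylation (POCl3, DMF) at the carbon between the pentyl and a methoxy group, para to the other methoxy group, should give 2,4-dimethoxy-6-pentylbenzaldehyde F2. Pinnick oxidation (NaClO2, NaH2PO4, 2-methyl-2-butene, tBuOH/H2O) then returns to the route at 9.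

Step 6. Formylation may go to C5 or to both C3 and C5, or the ester-deactivated ring may react too slowly. The fallback sets out from 12 and replaces innate selectivity by blocking. Benzylation of the non-chelated 4-hydroxyl (BnBr, 1 equiv, K2CO3, acetone, reflux) should give benzyl 4-(benzyloxy)-2-hydroxy-6-propylbenzoate F3. The single remaining free phenol has only one open ortho carbon, C3, so the magnesium-phenoxide-directed formylation (MgCl2, Et3N, paraformaldehyde) can deliver only benzyl 4-(benzyloxy)-3-formyl-2-hydroxy-6-propylbenzoate F4. Benzylation of the last phenol (BnBr, K2CO3, DMF) comes back to the route at 14.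

Step 9. O-acylation of the phenol flanked by two benzyloxy groups may be slow. The acylium ion would then be diverted into self-condensation or C-acylation. The fallback sets out from 13 and uses a less hindered ring B partner.
- Dakin oxidation of the ortho-hydroxy aldehyde (H2O2, NaOH, aqueous THF, 0 °C, N2) should give benzyl 2,3,4-trihydroxy-6-propylbenzoate F5.
- Benzylation of the most acidic 4-hydroxyl, para to the ester (BnBr, 1 equiv, KHCO3, DMF), should give benzyl 4-(benzyloxy)-2,3-dihydroxy-6-propylbenzoate F6.
- Coupling with 9 under the trifluoroacetic anhydride conditions should acylate the 3-hydroxyl, because the 2-hydroxyl is tied up in a hydrogen bond to the ester carbonyl. This should give benzyl 4-(benzyloxy)-3-[(2,4-dimethoxy-6-pentylbenzoyl)oxy]-2-hydroxy-6-propylbenzoate F7.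
- Hydrogenolysis over Pd/C in EtOAc comes back to the route at 19.

**Further compounds**
F1 | step 3 | 1,3-dimethoxy-5-pentylbenzene | CCCCCc1cc(OC)cc(OC)c1
F2 | step 3 | 2,4-dimethoxy-6-pentylbenzaldehyde | CCCCCc1cc(OC)cc(OC)c1C=O
F3 | step 6 | benzyl 4-(benzyloxy)-2-hydroxy-6-propylbenzoate | CCCc1cc(OCc2ccccc2)cc(O)c1C(=O)OCc1ccccc1
F4 | step 6 | benzyl 4-(benzyloxy)-3-formyl-2-hydroxy-6-propylbenzoate | CCCc1cc(OCc2ccccc2)c(C=O)c(O)c1C(=O)OCc1ccccc1
F5 | step 9 | benzyl 2,3,4-trihydroxy-6-propylbenzoate | CCCc1cc(O)c(O)c(O)c1C(=O)OCc1ccccc1
F6 | step 9 | benzyl 4-(benzyloxy)-2,3-dihydroxy-6-propylbenzoate | CCCc1cc(OCc2ccccc2)c(O)c(O)c1C(=O)OCc1ccccc1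
F7 | step 9 | benzyl 4-(benzyloxy)-3-[(2,4-dimethoxy-6-pentylbenzoyl)oxy]-2-hydroxy-6-propylbenzoate | CCCCCc1cc(OC)cc(OC)c1C(=O)Oc1c(OCc2ccccc2)cc(CCC)c(C(=O)OCc2ccccc2)c1O
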